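The route rests on reading rings A and B (C1–C10), the C8–O bond and the C11–C13/C16 methyl-ketone stub as a chair–chair-folded farnesylacetone whose terminal (E)-methyl, the future C18, is oxidised. In one Lewis-acid operation the (2S,3S)-epoxide of this chain forms C4–C5 and C9–C10 while its carbonyl oxygen captures the C8 cation, closing ring A, ring B and a dihydropyran and fixing C5, C8, C9 and C10, with C4 carrying axial methyl and equatorial CH2O. The precursor, a silyl-protected epoxy-farnesylacetone, lies three steps from farnesylacetone. Afterwards the C18 oxygen delivers the 6α-oxygen, and the released methyl ketone is grown into the butenolide side chain.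

Key step: step 4

Assumption: labdane numbering is used (C14/C15 for the olefination carbons, C2′–C5′ for the butenolide); the 6α-hydroxy-18-aldehyde and its five-membered lactol are taken to interconvert freely, so acid/methanol gives the cyclic methyl acetal and its hydrolysis returns the open hydroxy-aldehyde drawn for the target.

Step 1
Reactants: 1 (5E,9E)-farnesylacetone
Product: 2 (5E,9E,13E)-15-hydroxy-6,10,14-trimethylpentadeca-5,9,13-trien-2-one
Conditions: SeO2 (cat.), t-BuOOH, salicylic acid (cat.), CH2Cl2, 0 °C to rt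
Reagents that add atoms: tert-butyl hydroperoxide, CC(C)(C)OO; selenium dioxide, O=[Se]=O (relays the oxygen and is regenerated by the peroxide)
Why: Allylic oxidation by SeO2 (ene reaction, then [2,3]-sigmatropic shift) should take the (E)-methyl of the most exposed, terminal trisubstituted alkene, the ketone being inert at room temperature; no stereocentre is formed and the E geometry follows from the [2,3] shift.

Step 2
Reactants: 2 (5E,9E,13E)-15-hydroxy-6,10,14-trimethylpentadeca-5,9,13-trien-2-one
Product: 3 (5E,9E)-12-[(2S,3S)-3-(hydroxymethyl)-3-methyloxiran-2-yl]-6,10-dimethyldodeca-5,9-dien-2-one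
Conditions: Ti(OiPr)4 (cat.), L-(+)-diethyl tartrate (cat.), t-BuOOH, 4 Å molecular sieves, CH2Cl2, −20 °C
Reagents that add atoms: tert-butyl hydroperoxide, CC(C)(C)OO
Why: Sharpless asymmetric epoxidation acts only on the alkene of the allylic alcohol, and the L-(+)-tartrate catalyst should deliver oxygen to the face that gives the (2S,3S)-epoxide, which fixes C3 and C4 of the future ring A.

Step 3
Reactants: 3 (5E,9E)-12-[(2S,3S)-3-(hydroxymethyl)-3-methyloxiran-2-yl]-6,10-dimethyldodeca-5,9-dien-2-one
Product: 4 (5E,9E)-12-[(2S,3S)-3-(tert-butyldimethylsilyloxymethyl)-3-methyloxiran-2-yl]-6,10-dimethyldodeca-5,9-dien-2-one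
Conditions: TBSCl, imidazole, DMF, 0 °C to rt
Reagents that add atoms: tert-butyldimethylsilyl chloride, CC(C)(C)[Si](C)(C)Cl
Why: Standard silylation of the primary alcohol; the TBS ether tolerates the Lewis acid of step 4 and is later shed in the same acidic methanol that masks the enol ether (step 7).

Step 4
Reactants: 4 (5E,9E)-12-[(2S,3S)-3-(tert-butyldimethylsilyloxymethyl)-3-methyloxiran-2-yl]-6,10-dimethyldodeca-5,9-dien-2-one
Product: 5 18-(tert-butyldimethylsilyloxy)-8α,13-epoxy-14,15-dinorlabd-12-en-3β-ol
Conditions: MeAlCl2 (about 1.2 equiv), CH2Cl2, −78 °C; Et3N, then aq. NaHCO3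
Reagents that add atoms: none
Why: MeAlCl2 binds the epoxide oxygen, positive charge builds at tertiary C4, the C5=C10 alkene attacks C4 anti to the departing oxygen, the C8=C9 alkene takes the C10 cation and the uncomplexed carbonyl oxygen takes the C8 cation, giving a cyclic oxocarbenium ion that loses H-12 (the methyl on aluminium removes the proton as methane). The closest known reaction types are the Lewis-acid epoxy-polyene cyclisation and the oxygen-terminated cyclisation of farnesylacetone to the sclareol-oxide enol ether. Ring A closes 6-endo (epoxide opened at C4, both carbons of the C5=C10 alkene in the ring), ring B closes 6-endo on the C8=C9 alkene, and the dihydropyran closes by 6-endo attack of the carbonyl oxygen on C8. C4 is inverted, so the E-placed CH2OSi ends equatorial (α) and the methyl axial; C5 and C10 follow from anti addition across the E C5=C10 alkene in a chair relayed from the (3S)-epoxide, and C9 and C8 from anti addition across the E C8=C9 alkene in the second chair, giving the trans-decalin with equatorial C9 chain and equatorial 8α-oxygen. The step needs oxygen capture to outrun proton loss and hydride shifts; the six-membered reach of the carbonyl and the use of only about one equivalent of Lewis acid (so that the ketone is not tied up) should secure this, and any exocyclic enol-ether isomer converges with 5 in step 7.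

Step 5
Reactants: 5 18-(tert-butyldimethylsilyloxy)-8α,13-epoxy-14,15-dinorlabd-12-en-3β-ol
Product: 6 3β-O-(imidazol-1-ylthiocarbonyl) derivative of 5
Conditions: 1,1′-thiocarbonyldiimidazole, DMAP (cat.), toluene, 90 °C
Reagents that add atoms: 1,1′-thiocarbonyldiimidazole, S=C(n1ccnc1)n1ccnc1
Why: Thioacylation of the equatorial 3β-hydroxyl under neutral conditions forms no alkoxide, so the 1,3-related silyl ether cannot migrate and the acid-sensitive enol ether is untouched.

Step 6
Reactants: 6 3β-O-(imidazol-1-ylthiocarbonyl) derivative of 5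
Product: 7 18-(tert-butyldimethylsilyloxy)-8α,13-epoxy-14,15-dinorlabd-12-ene
Conditions: Bu3SnH, AIBN (cat.), toluene, 100 °C
Reagents that add atoms: none
Why: Barton–McCombie deoxygenation: the stannyl radical adds to C=S, C3–O scission gives a secondary radical with no β-leaving group, and hydrogen transfer removes the relay oxygen without touching the other centres.

Step 7
Reactants: 7 18-(tert-butyldimethylsilyloxy)-8α,13-epoxy-14,15-dinorlabd-12-ene
Product: 9 13ξ-methoxy-8α,13-epoxy-14,15-dinorlabdan-18-ol, via silyl methyl ketal 8 (not isolated)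
Conditions: HCl (cat.) in MeOH, 0 °C to rt; NaHCO3 quench
Reagents that add atoms: methanol, CO
Why: Acid-catalysed addition of methanol to the enol ether (through the oxocarbenium ion) gives a cyclic mixed ketal that masks both the C8 oxygen and the C13 carbonyl, and the same methanolic acid cleaves the primary silyl ether; C13 forms as an inconsequential epimer mixture (axial methoxy expected to prevail) that is erased in step 9.

Step 8
Reactants: 9 13ξ-methoxy-8α,13-epoxy-14,15-dinorlabdan-18-ol
Product: 10 13ξ-methoxy-6α,18:8α,13-diepoxy-14,15-dinorlabdane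
Conditions: PhI(OAc)2, I2, NaHCO3, cyclohexane, visible light, rt
Reagents that add atoms: none
Why: Suárez hypoiodite reaction: the 18-alkoxy radical has a single δ-hydrogen within reach, the equatorial 6α-H (C18 and 6α-H are syn-pentane related across C5), and after 1,5-hydrogen transfer and iodine capture the tethered oxygen can close only on the α face, which sets C6; the buffered medium and the absence of any other hydroxyl protect the ketal.

Step 9
Reactants: 10 13ξ-methoxy-6α,18:8α,13-diepoxy-14,15-dinorlabdane
Product: 12 8α-hydroxy-13-oxo-14,15-dinorlabdan-18,6α-olide, via lactone methyl ketal 11 (not isolated)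
Conditions: RuCl3·xH2O (cat.), NaIO4, CCl4/MeCN/H2O, rt; then 1 M HCl, THF, rt
Reagents that add atoms: NaIO4 (sodium periodate), [Na+].[O-][I](=O)(=O)=O; water, O
Why: RuO4 oxidation of an ether to a lactone should take the accessible C18 methylene and not the C6 methine, whose axial 6β-H is shielded by the C19 and C20 methyls, and the acidic finish hydrolyses the tertiary ketal to the δ-hydroxy ketone; no stereocentre changes.

Step 10
Reactants: 12 8α-hydroxy-13-oxo-14,15-dinorlabdan-18,6α-olide; 13 triethyl phosphonoacetate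
Product: 14 ethyl (13E)-8α-hydroxy-18-oxo-6α,18-epoxylabd-13-en-15-oate
Conditions: NaH, THF, 0 °C to 50 °C; E isomer separated by chromatography
Reagents that add atoms: none
Why: Horner–Wadsworth–Emmons olefination of the methyl ketone should favour the E-enoate (ester trans to the larger C12 chain); the lactone is neopentyl and non-enolisable, and a tertiary alkoxide does not add to the β,β-disubstituted enoate.

Step 11
Reactants: 14 ethyl (13E)-8α-hydroxy-18-oxo-6α,18-epoxylabd-13-en-15-oate
Product: 15 (13E)-6α,18-epoxylabd-13-ene-8α,15,18ξ-triol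
Conditions: i-Bu2AlH (excess), CH2Cl2, −78 °C; aq. KNaC4H4O6
Reagents that add atoms: none
Why: The aluminium hydride reduces the enoate 1,2 to the E-allylic alcohol and should stop the hindered γ-lactone at the lactol, since its aluminium hemiacetal survives at −78 °C until the quench; C18 forms as a mixture of anomers.

Step 12
Reactants: 15 (13E)-6α,18-epoxylabd-13-ene-8α,15,18ξ-triol
Product: 16 (13E)-18ξ-methoxy-6α,18-epoxylabd-13-ene-8α,15-diol
Conditions: MeOH, pyridinium p-toluenesulfonate (cat.), rt
Reagents that add atoms: methanol, CO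
Why: Fischer-type acetalisation of the lactol through its cyclic oxocarbenium ion masks C6–OH and the C18 aldehyde together, and this weak acid should neither ionise the primary allylic alcohol nor dehydrate the tertiary one.

Step 13
Reactants: 16 (13E)-18ξ-methoxy-6α,18-epoxylabd-13-ene-8α,15-diol
Product: 17 (13E)-8α-hydroxy-18ξ-methoxy-6α,18-epoxylabd-13-en-15-al
Conditions: MnO2, CH2Cl2, rt
Reagents that add atoms: none
Why: MnO2 oxidises only the allylic alcohol and does so under neutral conditions, so the E geometry of the enal and the acetal persist.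

Step 14
Reactants: 18 4-methylfuran-2(5H)-one
Product: 19 4-methyl-2-(trimethylsilyloxy)furan
Conditions: Me3SiOTf, Et3N, Et2O, 0 °C; filtration and distillation under argon
Reagents that add atoms: trimethylsilyl triflate, C[Si](C)(C)OS(=O)(=O)C(F)(F)F
Why: Soft enolisation and O-silylation of the butenolide give the aromatic 2-silyloxyfuran, the standard vinylogous nucleophile.

Step 15
Reactants: 17 (13E)-8α-hydroxy-18ξ-methoxy-6α,18-epoxylabd-13-en-15-al; 19 4-methyl-2-(trimethylsilyloxy)furan
Product: 21 (5′R)-5′-[(13E,15R)-8α,15-dihydroxy-18ξ-methoxy-6α,18-epoxylabd-13-en-15-yl]-4′-methylfuran-2′(5′H)-one, via trimethylsilyl ether 20 (not isolated)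
Conditions: Ti(OiPr)4 (cat.), (S)-BINOL (cat.), Et2O, −20 °C; then pyridinium p-toluenesulfonate (cat.), MeOH, 0 °C
Reagents that add atoms: none
Why: Catalytic asymmetric vinylogous Mukaiyama aldol addition: the BINOL–titanium Lewis acid activates the enal for 1,2-attack by furan C5′ and leaves the acetal alone; the (S)-ligand is expected to expose the Si face of C15 (15R, by analogy with other BINOL–titanium carbonyl additions; the antipodal ligand is used if the sense proves opposite), and the open transition state should give the threo C15/C5′ relationship usual for Lewis-acid additions of 2-silyloxyfurans (5′R). A silylated 8-hydroxyl would be freed in the methanolic finish.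

Step 16
Reactants: 21 (5′R)-5′-[(13E,15R)-8α,15-dihydroxy-18ξ-methoxy-6α,18-epoxylabd-13-en-15-yl]-4′-methylfuran-2′(5′H)-one
Product: 23 (14S,15R,5′R)-6α,18-methyl acetal of the target, via 14-hydroperoxide 22 (not isolated)
Conditions: O2, tetraphenylporphyrin (cat.), visible light, CH2Cl2, −10 °C; then PPh3
Reagents that add atoms: dioxygen, O=O
Why: Hydroxyl-directed Schenck ene reaction: 1,3-allylic strain between the C16 methyl and the C15 substituents fixes the conformer, singlet oxygen is steered to the face of the hydrogen-bonding 15-OH, bonds to C14 and abstracts hydrogen from the cis C16 methyl, which should give the threo (14S) hydroperoxide with the 13(16)-methylene; PPh3 reduces the O–O bond, and the electron-poor butenolide is inert.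

Step 17
Reactants: 23 (14S,15R,5′R)-6α,18-methyl acetal of the target
Product: 24 CNP0156243.1 (target)
Conditions: AcOH/THF/H2O, 35 °C
Reagents that add atoms: water, O
Why: Mild acid hydrolysis of the five-membered methyl acetal frees the 6α-hydroxyl and the C18 aldehyde; the tertiary alcohol, the allylic diol next to a 1,1-disubstituted alkene and the butenolide should tolerate these conditions, and no stereocentre is touched.

Compound list
1 | (5E,9E)-farnesylacetone | CC(C)=CCC/C(C)=C/CC/C(C)=C/CCC(C)=O | starting material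
2 | (5E,9E,13E)-15-hydroxy-6,10,14-trimethylpentadeca-5,9,13-trien-2-one | OC/C(C)=C/CC/C(C)=C/CC/C(C)=C/CCC(C)=O | intermediate
3 | (5E,9E)-12-[(2S,3S)-3-(hydroxymethyl)-3-methyloxiran-2-yl]-6,10-dimethyldodeca-5,9-dien-2-one | OC[C@]1(C)O[C@H]1CC/C(C)=C/CC/C(C)=C/CCC(C)=O | intermediate
4 | TBS ether of 3 (key-step precursor) | CC(C)(C)[Si](C)(C)OC[C@]1(C)O[C@H]1CC/C(C)=C/CC/C(C)=C/CCC(C)=O | intermediate
5 | 18-(tert-butyldimethylsilyloxy)-8α,13-epoxy-14,15-dinorlabd-12-en-3β-ol (key-step product) | CC1=CC[C@@H]2[C@@]3(C)CC[C@H](O)[C@@](C)(CO[Si](C)(C)C(C)(C)C)[C@@H]3CC[C@@]2(C)O1 | intermediate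
6 | 3β-O-(imidazol-1-ylthiocarbonyl) derivative of 5 | CC1=CC[C@@H]2[C@@]3(C)CC[C@H](OC(=S)n4ccnc4)[C@@](C)(CO[Si](C)(C)C(C)(C)C)[C@@H]3CC[C@@]2(C)O1 | intermediate
7 | 18-(tert-butyldimethylsilyloxy)-8α,13-epoxy-14,15-dinorlabd-12-ene | CC1=CC[C@@H]2[C@@]3(C)CCC[C@@](C)(CO[Si](C)(C)C(C)(C)C)[C@@H]3CC[C@@]2(C)O1 | intermediate
8 | 18-(tert-butyldimethylsilyloxy)-13ξ-methoxy-8α,13-epoxy-14,15-dinorlabdane (C13 epimers) | COC1(C)CC[C@@H]2[C@@]3(C)CCC[C@@](C)(CO[Si](C)(C)C(C)(C)C)[C@@H]3CC[C@@]2(C)O1 | intermediate (not isolated)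
9 | 13ξ-methoxy-8α,13-epoxy-14,15-dinorlabdan-18-ol | COC1(C)CC[C@@H]2[C@@]3(C)CCC[C@@](C)(CO)[C@@H]3CC[C@@]2(C)O1 | intermediate
10 | 13ξ-methoxy-6α,18:8α,13-diepoxy-14,15-dinorlabdane | COC1(C)CC[C@@H]2[C@@]3(C)CCC[C@@](C)(CO4)[C@@H]3[C@@H]4C[C@@]2(C)O1 | intermediate
11 | 13ξ-methoxy-8α,13-epoxy-14,15-dinorlabdan-18,6α-olide | COC1(C)CC[C@@H]2[C@@]3(C)CCC[C@@](C)(C(=O)O4)[C@@H]3[C@@H]4C[C@@]2(C)O1 | intermediate (not isolated)
12 | 8α-hydroxy-13-oxo-14,15-dinorlabdan-18,6α-olide | CC(=O)CC[C@@H]1[C@@]2(C)CCC[C@@](C)(C(=O)O3)[C@@H]2[C@@H]3C[C@@]1(C)O | intermediate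
13 | triethyl phosphonoacetate | CCOC(=O)CP(=O)(OCC)OCC | starting material
14 | ethyl (13E)-8α-hydroxy-18-oxo-6α,18-epoxylabd-13-en-15-oate | CCOC(=O)/C=C(\C)CC[C@@H]1[C@@]2(C)CCC[C@@](C)(C(=O)O3)[C@@H]2[C@@H]3C[C@@]1(C)O | intermediate
15 | (13E)-6α,18-epoxylabd-13-ene-8α,15,18ξ-triol (lactol, C18 anomers) | OC/C=C(\C)CC[C@@H]1[C@@]2(C)CCC[C@@](C)(C(O)O3)[C@@H]2[C@@H]3C[C@@]1(C)O | intermediate
16 | (13E)-18ξ-methoxy-6α,18-epoxylabd-13-ene-8α,15-diol | OC/C=C(\C)CC[C@@H]1[C@@]2(C)CCC[C@@](C)(C(OC)O3)[C@@H]2[C@@H]3C[C@@]1(C)O | intermediate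
17 | (13E)-8α-hydroxy-18ξ-methoxy-6α,18-epoxylabd-13-en-15-al | O=C/C=C(\C)CC[C@@H]1[C@@]2(C)CCC[C@@](C)(C(OC)O3)[C@@H]2[C@@H]3C[C@@]1(C)O | intermediate
18 | 4-methylfuran-2(5H)-one | CC1=CC(=O)OC1 | starting material
19 | 4-methyl-2-(trimethylsilyloxy)furan | Cc1coc(O[Si](C)(C)C)c1 | intermediate
20 | 15-O-trimethylsilyl ether of 21 | CC1=CC(=O)O[C@H]1[C@H](O[Si](C)(C)C)/C=C(\C)CC[C@@H]2[C@@]3(C)CCC[C@@](C)(C(OC)O4)[C@@H]3[C@@H]4C[C@@]2(C)O | intermediate (not isolated)
21 | (5′R)-5′-[(13E,15R)-8α,15-dihydroxy-18ξ-methoxy-6α,18-epoxylabd-13-en-15-yl]-4′-methylfuran-2′(5′H)-one | CC1=CC(=O)O[C@H]1[C@H](O)/C=C(\C)CC[C@@H]2[C@@]3(C)CCC[C@@](C)(C(OC)O4)[C@@H]3[C@@H]4C[C@@]2(C)O | intermediate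
22 | (14S,15S,5′R)-14-hydroperoxy-13(16)-ene acetal | C=C(CC[C@@H]1[C@@]2(C)CCC[C@@](C)(C(OC)O3)[C@@H]2[C@@H]3C[C@@]1(C)O)[C@H](OO)[C@@H](O)[C@@H]1OC(=O)C=C1C | intermediate (not isolated)
23 | (14S,15R,5′R)-6α,18-methyl acetal of the target | C=C(CC[C@@H]1[C@@]2(C)CCC[C@@](C)(C(OC)O3)[C@@H]2[C@@H]3C[C@@]1(C)O)[C@H](O)[C@@H](O)[C@@H]1OC(=O)C=C1C | intermediate
24 | CNP0156243.1 | C=C(CC[C@@H]1[C@@]2(C)CCC[C@@](C)(C=O)[C@@H]2[C@@H](O)C[C@@]1(C)O)[C@H](O)[C@@H](O)[C@@H]1OC(=O)C=C1C | target

Total steps: 17. Longest linear sequence: 16 steps (1 to 24 through steps 1–13 and 15–17; step 14 is the only side-branch step).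

Steps most likely to fail

1. Step 4 (key step). The Lewis acid may be held by the ketone oxygen, so that the C8 cation is quenched by proton loss, or the cascade stops after ring A, instead of being captured by oxygen. The fallback sets out from 4 and comes back at 5, and it separates the third ring closure from the carbocyclisation. Compound 4 is cyclised with an excess of MeAlCl2, so that the complexed carbonyl stays out and the cascade ends by proton loss, giving 18-(tert-butyldimethylsilyloxy)-3β-hydroxy-14,15-dinorlabd-8(17)-en-13-one F1 (with its endocyclic alkene isomers). In a second operation a catalytic Brønsted acid (camphorsulfonic acid or TfOH, CH2Cl2, low temperature) protonates the alkene, and the now free carbonyl oxygen takes the C8 cation to give 5. The stereochemical relay at C4, C5, C9 and C10 is unchanged because the carbocyclisation stays cationic.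

2. Step 8. β-Scission of the neopentyl 18-alkoxy radical (loss of formaldehyde) or elimination at C6 may outrun 1,5-hydrogen transfer and ether closure. The fallback sets out from 9 and comes back at 12, and it hands the hydrogen abstraction to a nitrogen radical that cannot fragment. Alcohol 9 is oxidised with Pr4N[RuO4] (cat.) and N-methylmorpholine N-oxide monohydrate in MeCN to 13ξ-methoxy-8α,13-epoxy-14,15-dinorlabdan-18-oic acid F2. This is converted with (COCl)2/pyridine and then NH3 into the primary amide F3. Photolysis of F3 with PhI(OAc)2 and I2 forms the N-iodoamide, whose amidyl radical abstracts 6α-H; closure through the amide oxygen gives the 18,6α-iminolactone F4. Treatment with 1 M HCl in THF hydrolyses the imine and the ketal together to give 12, which also makes the RuO4 step unnecessary.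

3. Step 15. The catalyst may give poor facial selectivity at C15, for example if the free tertiary 8-hydroxyl sequesters titanium, or poor threo selectivity. The fallback sets out from 17 and 19 and comes back at 21, and it replaces catalyst control of the C–C bond formation by a resolution. The addition is run with racemic BINOL/Ti(OiPr)4 and gives 20 together with the (15S,5′S) trimethylsilyl ether F5. The same methanolic finish gives 21 and its (15S,5′S) isomer F6. Sharpless kinetic resolution with Ti(OiPr)4, D-(−)-diisopropyl tartrate and t-BuOOH at −20 °C should epoxidise the faster-reacting (15S) allylic alcohol F6 to the (13R,14R,15R,5′S)-13,14-epoxy alcohol F7. The (15R) alcohol 21 is the slow-reacting partner and is recovered by chromatography.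

Further compounds
F1 | step 4 | 18-(tert-butyldimethylsilyloxy)-3β-hydroxy-14,15-dinorlabd-8(17)-en-13-one | CC(=O)CC[C@@H]1[C@@]2(C)CC[C@H](O)[C@@](C)(CO[Si](C)(C)C(C)(C)C)[C@@H]2CCC1=C
F2 | step 8 | 13ξ-methoxy-8α,13-epoxy-14,15-dinorlabdan-18-oic acid | COC1(C)CC[C@@H]2[C@@]3(C)CCC[C@@](C)(C(=O)O)[C@@H]3CC[C@@]2(C)O1
F3 | step 8 | 13ξ-methoxy-8α,13-epoxy-14,15-dinorlabdan-18-amide | COC1(C)CC[C@@H]2[C@@]3(C)CCC[C@@](C)(C(N)=O)[C@@H]3CC[C@@]2(C)O1
F4 | step 8 | 18-imino-13ξ-methoxy-6α,18:8α,13-diepoxy-14,15-dinorlabdane (iminolactone) | COC1(C)CC[C@@H]2[C@@]3(C)CCC[C@@](C)(C(=N)O4)[C@@H]3[C@@H]4C[C@@]2(C)O1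
F5 | step 15 | (15S,5′S) diastereomer of trimethylsilyl ether 20 | CC1=CC(=O)O[C@@H]1[C@@H](O[Si](C)(C)C)/C=C(\C)CC[C@@H]2[C@@]3(C)CCC[C@@](C)(C(OC)O4)[C@@H]3[C@@H]4C[C@@]2(C)O
F6 | step 15 | (15S,5′S) diastereomer of 21 | CC1=CC(=O)O[C@@H]1[C@@H](O)/C=C(\C)CC[C@@H]2[C@@]3(C)CCC[C@@](C)(C(OC)O4)[C@@H]3[C@@H]4C[C@@]2(C)O
F7 | step 15 | (13R,14R,15R,5′S)-13,14-epoxide of F6 | CC1=CC(=O)O[C@@H]1[C@@H](O)[C@H]2O[C@]2(C)CC[C@@H]3[C@@]4(C)CCC[C@@](C)(C(OC)O5)[C@@H]4[C@@H]5C[C@@]3(C)O
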